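**Plan of the route.** The oxolane (O1, C2–C5) carries two constitutionally identical halves, C2(Ar)–C3(Me) and C5(Ar)–C4(Me), with C3 and C4 both S; only C5 breaks the C2 axis through O1 and the middle of C3–C4. Cutting O1–C5 with inversion therefore leads to a C2-symmetric (S,S,S,S)-1,4-diol with homotopic hydroxyls. That diol is the product of two syn additions of H–OH (bonds C2–O, C5–O, C3–H, C4–H) to a flat, achiral (1E,3E)-1,4-diaryl-2,3-dimethylbutadiene, which is cut at C3–C4 into two alkenylboronates made from an arylpropyne. The oxolane is the last ring to form, by C–O closure alone. Configuration comes from one reagent-controlled, stereospecific operation and one SN2 closure. The pivalates make the SN2 closure possible and leave with base.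

Key step: step 5

Remarks:
- Ring numbering of the target (O1, C2–C5) is used for all intermediates in the text; in the names of open-chain compounds these carbons are chain positions 1–4. Ar = 3,5-dimethoxy-4-(pivaloyloxy)phenyl; pivalate = 2,2-dimethylpropanoate.
- Assumption: 4-bromo-2,6-dimethoxyphenol is bought.
- Assumption: IpcBH2 is used as a titrated solution set free beforehand from its commercial TMEDA adduct. The antipode from (−)-α-pinene is assigned by analogy with Brown's empirical face rule; the first run would confirm the sense, and the other antipode is equally available.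

Step 1
Reactants: 1 4-bromo-2,6-dimethoxyphenol
Product: 2 4-bromo-2,6-dimethoxyphenyl pivalate
Conditions: PivCl (1.3 equiv), Et3N (1.5 equiv), DMAP (0.1 equiv), CH2Cl2, 0 °C → rt
Reagents that add atoms: pivaloyl chloride, CC(C)(C)C(=O)Cl
Why: Acylation of the hindered phenol through the N-acylpyridinium ion (DMAP catalysis); the pivalate is more than a protecting group, since it makes the arene electron-poor, which step 6 needs, and it falls to methoxide at the end.

Step 2
Reactants: 2 4-bromo-2,6-dimethoxyphenyl pivalate
Product: 3 2,6-dimethoxy-4-(prop-1-yn-1-yl)phenyl pivalate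
Conditions: propyne (3 equiv), Pd(PhCN)2Cl2 (3 mol%), t-Bu3P·HBF4 (6 mol%), CuI (2 mol%), i-Pr2NH (2 equiv), dioxane, rt, sealed vessel
Reagents that add atoms: propyne, CC#C
Why: Sonogashira coupling, in which the bulky electron-rich phosphine lets the aryl bromide add to zerovalent palladium at room temperature, so the aryl ester is never exposed to hot amine.

Step 3
Reactants: 3 2,6-dimethoxy-4-(prop-1-yn-1-yl)phenyl pivalate
Product: 4 2,6-dimethoxy-4-[(Z)-2-(4,4,5,5-tetramethyl-1,3,2-dioxaborolan-2-yl)prop-1-en-1-yl]phenyl pivalate
Conditions: B2pin2 (1.1 equiv), CuCl (5 mol%), Xantphos (5 mol%), NaOt-Bu (10 mol%), MeOH (2 equiv), THF, rt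
Reagents that add atoms: bis(pinacolato)diboron, CC1(C)OB(OC1(C)C)B1OC(C)(C)C(C)(C)O1
Why: Copper-catalysed formal hydroboration of an aryl alkyl alkyne, in which the boryl complex of monovalent copper adds syn with copper on the aryl-bearing carbon and boron on the methyl-bearing carbon and methanol protonates the C–Cu bond with retention, so the aryl group ends trans to boron.

Step 4
Reactants: 4 2,6-dimethoxy-4-[(Z)-2-(4,4,5,5-tetramethyl-1,3,2-dioxaborolan-2-yl)prop-1-en-1-yl]phenyl pivalate (2 equiv)
Product: 5 (1E,3E)-1,4-bis[3,5-dimethoxy-4-(pivaloyloxy)phenyl]-2,3-dimethylbuta-1,3-diene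
Conditions: Pd(OAc)2 (5 mol%), K2CO3 (1.5 equiv), acetone–H2O (4:1), O2 (1 atm), rt
Reagents that add atoms: none
Why: Palladium-catalysed aerobic oxidative homocoupling of an alkenylboronate, in which two transmetalations onto divalent palladium and the reductive elimination proceed with retention at both sp2 carbons, so the Z boronate should give the E,E diene (C3–C4 bond) while dioxygen returns zerovalent palladium to the divalent state.

Step 5
Reactants: 5 (1E,3E)-1,4-bis[3,5-dimethoxy-4-(pivaloyloxy)phenyl]-2,3-dimethylbuta-1,3-diene
Product: 7 (1S,2S,3S,4S)-1,4-bis[3,5-dimethoxy-4-(pivaloyloxy)phenyl]-2,3-dimethylbutane-1,4-diol, via bis(isopinocampheylboryl) adduct 6 (not isolated)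
Conditions: IpcBH2 from (−)-α-pinene (2.6 equiv, 0.8 M), THF, −25 → 0 °C; MeOH; NaBO3·4H2O, THF–H2O, rt
Reagents that add atoms: sodium perborate, [Na+].[O-]OB=O; (isopinocampheyl)borane from (−)-α-pinene, C[C@@H]1[C@@H](B)C[C@H]2C[C@@H]1C2(C)C (boron and isopinocampheyl in 6 only)
Why: Proposed new method: each ArCH=C(Me) unit of 5 should add H–B of IpcBH2 syn through the concerted four-centre transition state, with boron on the less substituted benzylic carbons C2 and C5 and hydrogen on C3 and C4, and perborate then replaces each C–B bond by C–OH with retention. The closest known reaction type is the asymmetric hydroboration of trisubstituted aryl alkenes with IpcBH2, which has not been shown twice over on one conjugated 1,4-diaryl diene. No ring closes here; the oxolane closes in step 6. The C2/C3 and C5/C4 relative configuration follows from syn addition to the E alkenes, and the absolute sense at all four centres from the isopinocampheyl group, which by Brown's face rule for trisubstituted alkenes should put boron on the face that makes each carbinol S; equal sense at both ends gives the C2-symmetric 3,4-threo diol, and the second addition should be the matched case, since attack on C4=C5 anti to the C2 branch of the allylic centre C3, with the C3 hydrogen beside the C4 methyl, leads to the same array. The step needs regio-, face and diastereoselectivity: regioselectivity rests on the trisubstituted styrene pattern and the electron-poor arene, and since two reagent-controlled additions are coupled, one wrong face gives the separable meso diastereomer and only two wrong faces the enantiomer, so 7 should be purer in enantiomer than one addition alone would make it. The excess of the reactive monoalkylborane at low temperature is meant to outrun ring closure of the first, hindered dialkylborane onto the second alkene.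

Step 6
Reactants: 7 (1S,2S,3S,4S)-1,4-bis[3,5-dimethoxy-4-(pivaloyloxy)phenyl]-2,3-dimethylbutane-1,4-diol
Product: 8 (2S,3S,4S,5R)-2,5-bis[3,5-dimethoxy-4-(pivaloyloxy)phenyl]-3,4-dimethyloxolane (2,3-trans, 3,4-trans, 4,5-cis)
Conditions: PPh3 (1.5 equiv), DIAD (1.5 equiv), THF, 0 °C → rt
Reagents that add atoms: none
Why: Mitsunobu cyclodehydration (5-exo-tet), in which either of the two homotopic hydroxyls is activated as the alkoxyphosphonium ion and displaced by the other with inversion, which sets C5 as R and the 4,5-cis relationship; the acyloxy-substituted arene stabilises a benzylic cation no better than phenyl does, so SN2 should prevail over ionisation.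

Step 7
Reactants: 8 (2S,3S,4S,5R)-2,5-bis[3,5-dimethoxy-4-(pivaloyloxy)phenyl]-3,4-dimethyloxolane
Product: 9 4,4'-[(2S,3S,4S,5R)-3,4-dimethyloxolane-2,5-diyl]bis(2,6-dimethoxyphenol) (CNP0217414.2)
Conditions: NaOMe (3 equiv), MeOH–THF, 0 °C → rt; aq NH4Cl
Reagents that add atoms: none
Why: Methanolysis of the two aryl esters, with phenoxide as the leaving group, under basic conditions in which the benzylic ether centres C2 and C5 cannot ionise, followed by a near-neutral work-up that avoids acid epimerisation of the free phenol.

**Compound list**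

1 | 4-bromo-2,6-dimethoxyphenol | COc1cc(Br)cc(OC)c1O | starting material
2 | 4-bromo-2,6-dimethoxyphenyl pivalate | COc1cc(Br)cc(OC)c1OC(=O)C(C)(C)C | intermediate
3 | 2,6-dimethoxy-4-(prop-1-yn-1-yl)phenyl pivalate | CC#Cc1cc(OC)c(OC(=O)C(C)(C)C)c(OC)c1 | intermediate
4 | 2,6-dimethoxy-4-[(Z)-2-(4,4,5,5-tetramethyl-1,3,2-dioxaborolan-2-yl)prop-1-en-1-yl]phenyl pivalate (aryl trans to boron) | C/C(=C\c1cc(OC)c(OC(=O)C(C)(C)C)c(OC)c1)B1OC(C)(C)C(C)(C)O1 | intermediate
5 | (1E,3E)-1,4-bis[3,5-dimethoxy-4-(pivaloyloxy)phenyl]-2,3-dimethylbuta-1,3-diene | COc1cc(/C=C(C)/C(C)=C/c2cc(OC)c(OC(=O)C(C)(C)C)c(OC)c2)cc(OC)c1OC(=O)C(C)(C)C | intermediate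
6 | 1,4-bis[hydrido(isopinocampheyl)boryl] adduct of 5: boron on C2 and C5 in the positions of the hydroxyls of 7, hydrogen on C3 and C4, isopinocampheyl from (−)-α-pinene (drawn as the monomer) | C[C@@H]1[C@@H](B[C@H](c3cc(OC)c(OC(=O)C(C)(C)C)c(OC)c3)[C@@H](C)[C@H](C)[C@H](B[C@H]3C[C@H]4C[C@@H]([C@@H]3C)C4(C)C)c3cc(OC)c(OC(=O)C(C)(C)C)c(OC)c3)C[C@H]2C[C@@H]1C2(C)C | intermediate
7 | (1S,2S,3S,4S)-1,4-bis[3,5-dimethoxy-4-(pivaloyloxy)phenyl]-2,3-dimethylbutane-1,4-diol (C2-symmetric) | O[C@H](c1cc(OC)c(OC(=O)C(C)(C)C)c(OC)c1)[C@@H](C)[C@H](C)[C@H](O)c1cc(OC)c(OC(=O)C(C)(C)C)c(OC)c1 | intermediate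
8 | (2S,3S,4S,5R)-2,5-bis[3,5-dimethoxy-4-(pivaloyloxy)phenyl]-3,4-dimethyloxolane (2,3-trans, 3,4-trans, 4,5-cis) | COc1cc([C@H]2O[C@@H](c3cc(OC)c(OC(=O)C(C)(C)C)c(OC)c3)[C@@H](C)[C@@H]2C)cc(OC)c1OC(=O)C(C)(C)C | intermediate
9 | 4,4'-[(2S,3S,4S,5R)-3,4-dimethyloxolane-2,5-diyl]bis(2,6-dimethoxyphenol) | COc1cc([C@H]2O[C@@H](c3cc(OC)c(O)c(OC)c3)[C@@H](C)[C@@H]2C)cc(OC)c1O | target

Total step count: 7. Longest linear sequence: 7 steps (1 → 9).

**Steps most likely to fail**

Step 5. Three processes threaten it. The first-formed dialkylborane may close onto the second alkene (cyclic hydroboration to a borolane), a substrate-relayed path that the same conformational analysis predicts to give the meso array. The face selectivity of the reagent may be too low. The second addition may stall if the dialkylborane dimer separates. The fallback uses known chemistry and runs from 3 to 7: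
- Gold-catalysed Markovnikov hydration of 3 (Ph3PAuNTf2, aqueous dioxane) would give the aryl ethyl ketone 2,6-dimethoxy-4-propanoylphenyl pivalate F1.
- Its lithium enolate (LDA, THF, −78 °C) would be dimerised with CuCl2 to the 1,4-diketone, from which the racemic threo isomer, rac-(2S,3S)-1,4-bis[3,5-dimethoxy-4-(pivaloyloxy)phenyl]-2,3-dimethylbutane-1,4-dione F2, is taken; the meso isomer is returned after base equilibration.
- Catalyst-controlled reduction of both carbonyl groups with the required enantiomer of Me-CBS and BH3·SMe2 should make both carbinols S. The (2S,3S) enantiomer of F2 then gives 7, and the (2R,3R) enantiomer gives the separable diastereomer (1S,2R,3R,4S)-1,4-bis[3,5-dimethoxy-4-(pivaloyloxy)phenyl]-2,3-dimethylbutane-1,4-diol F3.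
- The route is rejoined at 7, at the price of half the material.

Step 6. The alkoxyphosphonium ion may ionise, which would lose the inversion and drift to the all-trans ring, or it may eliminate to the styrene.

Step 4. Peroxide formed under aerobic palladium catalysis may oxidise the carbon–boron bond; protodeboronation and loss of alkene geometry are the other risks. The fallback replaces homocoupling by cross-coupling and runs from 4 to 5:
- Part of 4 would be converted with retention (NIS, MeCN) into the alkenyl iodide (E)-4-(2-iodoprop-1-en-1-yl)-2,6-dimethoxyphenyl pivalate F4.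
- F4 would be joined with the remaining 4 by Suzuki–Miyaura coupling (Pd(PPh3)4, K3PO4, dioxane–H2O, 60 °C, air excluded) to give 5.

**Further compounds**

F1 | step 5 | 2,6-dimethoxy-4-propanoylphenyl pivalate | CCC(=O)c1cc(OC)c(OC(=O)C(C)(C)C)c(OC)c1
F2 | step 5 | rac-(2S,3S)-1,4-bis[3,5-dimethoxy-4-(pivaloyloxy)phenyl]-2,3-dimethylbutane-1,4-dione (racemic threo; one enantiomer drawn) | O=C(c1cc(OC)c(OC(=O)C(C)(C)C)c(OC)c1)[C@@H](C)[C@H](C)C(=O)c1cc(OC)c(OC(=O)C(C)(C)C)c(OC)c1
F3 | step 5 | (1S,2R,3R,4S)-1,4-bis[3,5-dimethoxy-4-(pivaloyloxy)phenyl]-2,3-dimethylbutane-1,4-diol | O[C@H](c1cc(OC)c(OC(=O)C(C)(C)C)c(OC)c1)[C@H](C)[C@@H](C)[C@H](O)c1cc(OC)c(OC(=O)C(C)(C)C)c(OC)c1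
F4 | step 4 | (E)-4-(2-iodoprop-1-en-1-yl)-2,6-dimethoxyphenyl pivalate | C/C(=C\c1cc(OC)c(OC(=O)C(C)(C)C)c(OC)c1)I
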